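The route rests on disconnecting the C1–O1 and C6–O6 bonds of the six-membered carbocycle. The unit C7–C1(O1)–C6(O6) is then recognised as the carboxyl, ipso and ortho carbons of benzoic acid, and the ring as its benzene ring. A whole-cell benzoate 1,2-dioxygenase makes both C–O bonds in one operation. It dearomatises the arene and sets the quaternary carbinol C1, with C7 attached, in the absolute configuration of the target, leaving a diene for later oxidation of C2=C3. The precursor is benzoic acid itself, fed as PhCO2Na. The remaining steps only adjust oxidation level, protecting groups and the configuration at C6.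

Key step: step 1

Remark: locants follow the carbocycle numbering C1 = C(OH)(CH2OH), C2 = CHOH, C3 = CHOBz, C4=C5, C6 = CHOBz, C7 = exocyclic carbon, with O1–O7 the oxygens on these carbons; β is the ring face that carries C7 (and O2, O3, O6 in the target) and α the face of O1; descriptors given with these locants refer to this numbering; the NADH used by the dioxygenase is assumed to be regenerated by the growing cells from fructose and is treated as catalytic.

Step 1
Reactants: 1 benzoic acid
Product: 2 (1S,2R)-1,2-dihydroxycyclohexa-3,5-diene-1-carboxylic acid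
Conditions: Cupriavidus necator B9 (Ralstonia eutropha B9, diol-dehydrogenase-deficient mutant) whole cells expressing benzoate 1,2-dioxygenase, PhCO2Na feed, fructose, mineral salts medium, air, pH 7, 30 °C; then pH 3 at 0 °C, EtOAc extraction
Reagents that add atoms: dioxygen, O=O
Why: The Rieske [2Fe–2S] cluster relays two electrons from NADH to a mononuclear non-haem iron centre, which activates O2 and transfers both oxygen atoms to the same face of the C1=C6 bond of carboxylate-bound benzoate, so that C1–O1 and C6–O6 form in a syn addition and the arene is dearomatised. The reaction type is microbial arene cis-dihydroxylation by a ring-hydroxylating dioxygenase, and it is the native reaction of this enzyme on its natural substrate. No ring is closed; the six-membered carbocycle of benzoic acid is carried over as a cyclohexa-3,5-diene. The substrate is achiral, so both new stereocentres (C1 S and C6 R, O1 and O6 cis) are set by the chiral active site alone. The step needs ipso,ortho regioselectivity and discrimination of the two enantiotopic ortho carbons, both secured by anchoring of the carboxylate in the binding pocket, and it needs the diol to accumulate, which the missing diol dehydrogenase of the blocked mutant secures.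

Step 2
Reactants: 2 (1S,2R)-1,2-dihydroxycyclohexa-3,5-diene-1-carboxylic acid, 3 2,2-dimethoxypropane
Product: 5 methyl (3aS,7aR)-2,2-dimethyl-3a,7a-dihydro-1,3-benzodioxole-3a-carboxylate, via acetonide acid 4 (not isolated)
Conditions: 2,2-dimethoxypropane, TsOH·H2O (cat.), acetone, rt; then K2CO3, MeI, same flask, rt
Reagents that add atoms: 2,2-dimethoxypropane (3), COC(C)(C)OC; iodomethane, CI
Why: Acid-catalysed transketalisation of the cis-1,2-diol followed by SN2 O-alkylation of the potassium carboxylate should give the ester acetonide, in which the cis ring fusion is dictated by the cis diol, no stereocentre is touched, and the ketal suppresses acid-promoted rearomatisation of the diene diol.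

Step 3
Reactants: 5 methyl (3aS,7aR)-2,2-dimethyl-3a,7a-dihydro-1,3-benzodioxole-3a-carboxylate
Product: 6 [(3aR,7aR)-2,2-dimethyl-3a,7a-dihydro-1,3-benzodioxol-3a-yl]methanol
Conditions: LiAlH4, THF, 0 °C; then H2O, NaOH (aq)
Reagents that add atoms: none
Why: Hydride reduction of the ester with LiAlH4 should give the primary alcohol C7–OH, since the ketal and the unactivated diene are inert to hydride and no stereocentre is affected (the descriptor at C3a changes only through the priority rules).

Step 4
Reactants: 6 [(3aR,7aR)-2,2-dimethyl-3a,7a-dihydro-1,3-benzodioxol-3a-yl]methanol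
Product: 8 (3aS,4R,5R,7aR)-3a-(hydroxymethyl)-2,2-dimethyl-3a,4,5,7a-tetrahydro-1,3-benzodioxole-4,5-diol, via osmate ester 7 (not isolated)
Conditions: OsO4 (1.05 equiv), TMEDA (1.1 equiv), CH2Cl2, −78 °C; then Na2SO3 (aq), THF, reflux
Reagents that add atoms: osmium tetroxide, O=[Os](=O)(=O)=O
Why: In this hydrogen-bond-directed syn-dihydroxylation the homoallylic O7–H binds an oxo ligand of the OsO4–TMEDA complex and should steer the [3+2] addition to the neighbouring C2=C3 bond instead of the remote C4=C5 bond, with O2 and O3 both entering on the β face because that face carries C7 and lies opposite the α-fused acetonide; sulfite then releases the diol from the osmate ester.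

Step 5
Reactants: 8 (3aS,4R,5R,7aR)-3a-(hydroxymethyl)-2,2-dimethyl-3a,4,5,7a-tetrahydro-1,3-benzodioxole-4,5-diol, 9 benzoyl chloride
Product: 11 3-O-benzoyl-2,7-O-(di-tert-butylsilylene)-1,6-O-isopropylidene-(1R,2R,3R,6R)-1-(hydroxymethyl)cyclohex-4-ene-1,2,3,6-tetrol, via silylene alcohol 10 (not isolated)
Conditions: tBu2Si(OTf)2 (1.05 equiv), pyridine, CH2Cl2, −40 → 0 °C; then BzCl, DMAP (cat.), 0 °C → rt
Reagents that add atoms: di-tert-butylsilyl bis(trifluoromethanesulfonate), CC(C)(C)[Si](OS(=O)(=O)C(F)(F)F)(OS(=O)(=O)C(F)(F)F)C(C)(C)C; benzoyl chloride (9), O=C(Cl)c1ccccc1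
Why: Silylene formation should start at the primary O7–H and close the six-membered 1,3-dioxasilinane on the cis-disposed O2 (preferred over a five-membered ring across O2/O3), which leaves O3–H as the only free hydroxyl for DMAP-catalysed acylation; no stereocentre changes.

Step 6
Reactants: 11 3-O-benzoyl-2,7-O-(di-tert-butylsilylene)-1,6-O-isopropylidene-(1R,2R,3R,6R)-1-(hydroxymethyl)cyclohex-4-ene-1,2,3,6-tetrol
Product: 12 3-O-benzoyl-2,7-O-(di-tert-butylsilylene)-(1R,2R,3R,6R)-1-(hydroxymethyl)cyclohex-4-ene-1,2,3,6-tetrol
Conditions: TFA–H2O (9:1), 0 °C, short contact time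
Reagents that add atoms: none
Why: Acid-catalysed ketal hydrolysis through the oxocarbenium ion should be faster than attack of water at the silicon shielded by two tert-butyl groups and leaves the benzoate alone, and since the C1–O1 and C6–O6 bonds are not broken the cis α,α-diol is freed with retention.

Step 7
Reactants: 12 3-O-benzoyl-2,7-O-(di-tert-butylsilylene)-(1R,2R,3R,6R)-1-(hydroxymethyl)cyclohex-4-ene-1,2,3,6-tetrol
Product: 13 (1S,2R,3R)-3-O-benzoyl-2,7-O-(di-tert-butylsilylene)-1,2,3-trihydroxy-1-(hydroxymethyl)cyclohex-4-en-6-one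
Conditions: IBX, DMSO, rt
Reagents that add atoms: none
Why: IBX oxidation of the secondary allylic C6–OH should give the enone, because IBX converts 1,2-diols into α-ketols without glycol cleavage, the tertiary O1–H cannot be oxidised, and C1 carries no hydrogen through which O2 could be eliminated.

Step 8
Reactants: 13 (1S,2R,3R)-3-O-benzoyl-2,7-O-(di-tert-butylsilylene)-1,2,3-trihydroxy-1-(hydroxymethyl)cyclohex-4-en-6-one
Product: 14 3-O-benzoyl-2,7-O-(di-tert-butylsilylene)-(1R,2R,3R,6S)-1-(hydroxymethyl)cyclohex-4-ene-1,2,3,6-tetrol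
Conditions: Me4NBH(OAc)3, MeCN–AcOH (1:1), −20 °C
Reagents that add atoms: none
Why: In this Evans–Saksena hydroxyl-directed reduction the borohydride exchanges onto the only free hydroxyl, the α-oriented tertiary O1–H, and should deliver hydride in a 1,2-sense to the α face of C6=O, which is also the open face because C7 and the silylene ring cover the β face, so that O6 ends up β (6S) and trans to O1.

Step 9
Reactants: 14 3-O-benzoyl-2,7-O-(di-tert-butylsilylene)-(1R,2R,3R,6S)-1-(hydroxymethyl)cyclohex-4-ene-1,2,3,6-tetrol, 9 benzoyl chloride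
Product: 15 3,6-di-O-benzoyl-2,7-O-(di-tert-butylsilylene)-(1R,2R,3R,6S)-1-(hydroxymethyl)cyclohex-4-ene-1,2,3,6-tetrol
Conditions: BzCl, pyridine, DMAP (cat.), CH2Cl2, 0 °C → rt
Reagents that add atoms: benzoyl chloride (9), O=C(Cl)c1ccccc1
Why: DMAP-catalysed acylation should esterify the secondary allylic O6–H while the tertiary O1–H stays free, and the configuration at C6 is retained because the C6–O6 bond is not involved.

Step 10
Reactants: 15 3,6-di-O-benzoyl-2,7-O-(di-tert-butylsilylene)-(1R,2R,3R,6S)-1-(hydroxymethyl)cyclohex-4-ene-1,2,3,6-tetrol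
Product: 16 (1R,4S,5S,6R)-5,6-dihydroxy-5-(hydroxymethyl)cyclohex-2-ene-1,4-diyl dibenzoate
Conditions: HF·pyridine, THF–pyridine, 0 °C → rt
Reagents that add atoms: none
Why: Fluoride-mediated desilylation under buffered, weakly acidic conditions should free O2–H and O7–H without the base-induced 1,2- or 1,3-benzoyl migration that a basic fluoride source could trigger, and no stereocentre is touched.

Compound list
1 | benzoic acid | O=C(O)c1ccccc1 | starting material
2 | (1S,2R)-1,2-dihydroxycyclohexa-3,5-diene-1-carboxylic acid | O[C@@H]1C=CC=C[C@@]1(O)C(=O)O | intermediate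
3 | 2,2-dimethoxypropane | COC(C)(C)OC | starting material
4 | (3aS,7aR)-2,2-dimethyl-3a,7a-dihydro-1,3-benzodioxole-3a-carboxylic acid (acetonide acid, not isolated) | CC1(C)O[C@@H]2C=CC=C[C@@]2(O1)C(=O)O | intermediate
5 | methyl (3aS,7aR)-2,2-dimethyl-3a,7a-dihydro-1,3-benzodioxole-3a-carboxylate | CC1(C)O[C@@H]2C=CC=C[C@@]2(O1)C(=O)OC | intermediate
6 | [(3aR,7aR)-2,2-dimethyl-3a,7a-dihydro-1,3-benzodioxol-3a-yl]methanol | CC1(C)O[C@@H]2C=CC=C[C@@]2(O1)CO | intermediate
7 | cyclic osmate ester of 8 across O2 and O3 on the β face, hexavalent osmium chelated by TMEDA (TMEDA drawn as a separate component; not isolated) | CC1(C)O[C@@H]2C=C[C@@H](O[Os]3(=O)=O)[C@@H](O3)[C@@]2(O1)CO.CN(C)CCN(C)C | intermediate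
8 | (3aS,4R,5R,7aR)-3a-(hydroxymethyl)-2,2-dimethyl-3a,4,5,7a-tetrahydro-1,3-benzodioxole-4,5-diol (O1,O6-acetonide α; O2–H, O3–H and C7 β) | CC1(C)O[C@@H]2C=C[C@@H](O)[C@@H](O)[C@@]2(O1)CO | intermediate
9 | benzoyl chloride | O=C(Cl)c1ccccc1 | starting material
10 | 2,7-O-(di-tert-butylsilylene)-1,6-O-isopropylidene-(1R,2R,3R,6R)-1-(hydroxymethyl)cyclohex-4-ene-1,2,3,6-tetrol (free O3–H; not isolated) | CC1(C)O[C@@H]2C=C[C@@H](O)[C@@H](O[Si]3(C(C)(C)C)C(C)(C)C)[C@@]2(O1)CO3 | intermediate
11 | 3-O-benzoyl-2,7-O-(di-tert-butylsilylene)-1,6-O-isopropylidene-(1R,2R,3R,6R)-1-(hydroxymethyl)cyclohex-4-ene-1,2,3,6-tetrol | CC1(C)O[C@@H]2C=C[C@@H](OC(=O)c4ccccc4)[C@@H](O[Si]3(C(C)(C)C)C(C)(C)C)[C@@]2(O1)CO3 | intermediate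
12 | 3-O-benzoyl-2,7-O-(di-tert-butylsilylene)-(1R,2R,3R,6R)-1-(hydroxymethyl)cyclohex-4-ene-1,2,3,6-tetrol (O1–H and O6–H free, cis, both α) | O[C@@H]1C=C[C@@H](OC(=O)c3ccccc3)[C@@H](O[Si]2(C(C)(C)C)C(C)(C)C)[C@@]1(O)CO2 | intermediate
13 | (1S,2R,3R)-3-O-benzoyl-2,7-O-(di-tert-butylsilylene)-1,2,3-trihydroxy-1-(hydroxymethyl)cyclohex-4-en-6-one (free tertiary O1–H α) | O=C1C=C[C@@H](OC(=O)c3ccccc3)[C@@H](O[Si]2(C(C)(C)C)C(C)(C)C)[C@@]1(O)CO2 | intermediate
14 | 3-O-benzoyl-2,7-O-(di-tert-butylsilylene)-(1R,2R,3R,6S)-1-(hydroxymethyl)cyclohex-4-ene-1,2,3,6-tetrol (O6–H β, trans to O1–H) | O[C@H]1C=C[C@@H](OC(=O)c3ccccc3)[C@@H](O[Si]2(C(C)(C)C)C(C)(C)C)[C@@]1(O)CO2 | intermediate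
15 | 3,6-di-O-benzoyl-2,7-O-(di-tert-butylsilylene)-(1R,2R,3R,6S)-1-(hydroxymethyl)cyclohex-4-ene-1,2,3,6-tetrol | O=C(O[C@H]1C=C[C@@H](OC(=O)c3ccccc3)[C@@H](O[Si]2(C(C)(C)C)C(C)(C)C)[C@@]1(O)CO2)c1ccccc1 | intermediate
16 | (1R,4S,5S,6R)-5,6-dihydroxy-5-(hydroxymethyl)cyclohex-2-ene-1,4-diyl dibenzoate, i.e. (1S,2R,3R,6S) in the numbering of the remark | O=C(O[C@H]1C=C[C@@H](OC(=O)c2ccccc2)[C@@H](O)[C@@]1(O)CO)c1ccccc1 | target

Total step count: 10
Longest linear sequence: 10 steps (1 → 16)

Steps most likely to fail

Step 4. The risk is loss of regiocontrol: osmylation of the less hindered C4=C5 bond can compete when the hydrogen bond from O7–H is not decisive, and a second osmylation of the product is a further loss channel. The fallback sets out from 6 and comes back at 8, and it replaces hydrogen-bond direction by a covalent metal-alkoxide template. VO(acac)2-catalysed epoxidation with tert-butyl hydroperoxide, in which the vanadium alkoxide of O7 delivers oxygen to the homoallylic C2=C3 bond on the β face, should give the 2β,3β-epoxy alcohol F1. Pd(PPh3)4 (zerovalent palladium) under CO2 in THF should then ionise the vinyl epoxide at C3 with inversion; the C2 alkoxide takes up CO2 and the carbonate closes on C3 anti to palladium, so that the cis-fused β-carbonate F2 forms with net retention. Methanolysis with K2CO3 in MeOH returns triol 8.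

Step 6. The risk is loss of protecting-group orthogonality: hydrolysis at silicon may accompany cleavage of the acetonide. The fallback sets out from 11 and comes back at 13; it gives up the selectivity and re-installs the silylene after the oxidation. Prolonged aqueous TFA at rt should remove both groups and give the 3-O-benzoyl tetraol F3. MnO2 in CH2Cl2 should oxidise only the allylic C6–OH, since O3 is esterified and O2–H and O7–H are not allylic, and give the enone triol F4. tBu2Si(OTf)2 with pyridine then bridges O7 and O2, the only 1,3-diol left once C6 is a ketone, and delivers 13.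

Step 8. The risk is poor facial selectivity of hydride delivery (β-face attack would return 12) or competing conjugate reduction. The fallback sets out from 13 and comes back at 14 without any new compound (entry F0). It replaces substrate direction by catalyst control: a Corey–Bakshi–Shibata reduction with the 2-methyl-oxazaborolidine and catecholborane at −78 °C. If C1 acts as the large group, the (R)-configured catalyst should give the 6S alcohol; both antipodes of the catalyst would be tried.

Further compounds
F1 | step 4 | 2β,3β-epoxide of alcohol 6 (oxirane across C2–C3 on the face of C7; O1,O6-acetonide α; C4=C5 retained) | CC1(C)O[C@@H]2C=C[C@@H](O3)[C@@H]3[C@@]2(O1)CO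
F2 | step 4 | O2,O3-cyclic carbonate of triol 8 (carbonate cis-fused on the β face) | CC1(C)O[C@@H]2C=C[C@@H](OC3=O)[C@@H](O3)[C@@]2(O1)CO
F3 | step 6 | 3-O-benzoyl-(1R,2R,3R,6R)-1-(hydroxymethyl)cyclohex-4-ene-1,2,3,6-tetrol (O1–H and O6–H α; O2–H β) | O[C@@H]1C=C[C@@H](OC(=O)c2ccccc2)[C@@H](O)[C@@]1(O)CO
F4 | step 6 | (1S,2R,3R)-3-O-benzoyl-1,2,3-trihydroxy-1-(hydroxymethyl)cyclohex-4-en-6-one | O=C1C=C[C@@H](OC(=O)c2ccccc2)[C@@H](O)[C@@]1(O)CO
F0 | step 8 | none | none
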